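Amounts come first here: whichever step consumes a partner, one by-product appears, and each by-product can hold one starting material as idle adduct, which counts as reacted.

    partner + first product → double product + by-product (k1 = 0.89 M⁻¹ min⁻¹)
    starting material + partner → first product + by-product (k2 = 2.3 M⁻¹ min⁻¹)
    starting material + by-product ⇌ idle adduct, settled at all times (K3 = 310 M⁻¹)

- delta: starting material 0.50 M; partner 0.550 M; time 80 min
- gamma: starting material 0.50 M; partner 1.10 M; time 80 min

* part of the starting material that has reacted at the end, delta
* part of the starting material that has reacted at the end, gamma
* what raising the concentration of partner from its lowest to its highest value here does to the part of the starting material that has reacted (changes below 5 percentage points count as none) (it falls / it rises / no change)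

- for by-product the idle adduct is counted in
- what has gone from starting material into another species counts as reacted, even if it can come back
- run time (delta): 80 min

We reckon two extremes. Take first product as inert: by-product then matches the unconverted starting material once a fraction 0.5 of the charge has converted, and free starting material equals free by-product. That common value, the square root of the charge over 2 times 310 M⁻¹, is the stand-off level, 0.0284 M. It puts the reacted part at 94.3% in either flask at that moment, a mark passed early, since the half-life of starting material, 0.55 min, is short against 80 min. It is no end point: in this extreme, delta still holds 0.300 M of partner at the mark and gamma 0.850 M, more than the free starting material, so conversion goes on and the reacted part climbs past it.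

Now take first product as converted at once, so each conversion costs two partners. Delta then consumes its 0.550 M of partner and holds 0.325 M of by-product beyond the unconverted starting material, which gives 99.6% reacted. Gamma, with 2.20 equivalents, reaches 100%. The half-life of first product, 1.4 min, is short against 80 min, so we commit to the second extreme: a change under 5 percentage points.

The forecast gave 99.5% for delta, 99.8% for gamma and no change, holding that “adducted material counts as reacted”. Our own figure for delta is 99.6%.

The flask gives 99.5% for delta and 99.9% for gamma, a change of 0.34 points: no change.

Both stand above the stand-off's 94.3%. A flask like gamma with 0.28 M of partner, 0.560 equiv, gets the same reckoning. With inert first product, by-product exceeds the unconverted starting material by 0.0600 M; with instant conversion, it falls short by 0.0800 M. The two amounts should therefore nearly match, which gives the stand-off level and 94.3% reacted. Partner is the limiting reagent there, with 0% left at 80.0 min, when that flask reads 94.1% reacted.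

(The numbers were chosen freely; no experiment stands behind them.)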